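**Retrosynthetic overview**

- The route rests on the acyclic central unit: C2 of the but-2-enoate carries the carboxyl carbon C1 and an oxymethylene carbon, and these two arms differ only in lying cis or trans to the C4 methyl on C3. The Z geometry of C2=C3 is therefore a choice between the two CH2OH groups of 2-ethylidenepropane-1,3-diol.
- First disconnection: the benzylic ester C–O bond, giving the Z-acid and (S)-1-(3,4,5-trimethoxyphenyl)propan-1-ol; the alcohol comes from 3,4,5-trimethoxybenzaldehyde by catalytic enantioselective ethylation.
- Second: the carboxyl group goes back to the CH2OH that lies cis to the methyl in the (E)-monoangelate of the diol.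
- Third: the angelate C–O bond is made by lipase-mediated angeloyl transfer from angelic anhydride to the CH2OH trans to the methyl; the diol comes from diethyl ethylidenemalonate by hydride reduction.
- No ring is formed; the only ring, the 3,4,5-trimethoxybenzene, is bought.

Key step: step 2

Remark: angelic anhydride is taken as a purchased reagent; if it has to be made, angelic acid and a carbodiimide give it in one operation.
Remark: aluminium and zinc alkoxides that exist only until aqueous work-up (steps 1 and 5) are not counted as separate intermediates.

**Route**

Step 1
Reactants: 1 diethyl ethylidenemalonate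
Product: 2 2-ethylidenepropane-1,3-diol
Conditions: i-Bu2AlH (4.5 equiv), CH2Cl2, −78 → 0 °C; aq potassium sodium tartrate, continuous EtOAc extraction
Reagents that add atoms: none
Why: Ester reduction by i-Bu2AlH, an electrophilic hydride that attacks the two ester carbonyls 1,2 in preference to the conjugate position, is the usual way from alkylidenemalonates to 2-alkylidenepropane-1,3-diols, and the product has two identical CH2OH arms and therefore no alkene isomers.

Step 2
Reactants: 2 2-ethylidenepropane-1,3-diol; 3 angelic anhydride [(2Z)-2-methylbut-2-enoic anhydride]
Product: 4 (E)-2-(hydroxymethyl)but-2-enyl angelate [ester on the CH2 trans to the C3 methyl; free CH2OH cis to it]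
Conditions: Burkholderia cepacia lipase (immobilised), 3 (1.1 equiv), 4 Å molecular sieves, t-BuOMe, 30 °C; enzyme filtered off at the monoester stage
Reagents that add atoms: none
Why: Proposed new method: the active-site serine of the lipase is acylated by anhydride 3 with loss of angelic acid, and the angeloyl enzyme is then attacked by the hydroxymethyl group of 2 that can reach it; the closest known reaction is the lipase-catalysed monoacetylation of 2-alkylidenepropane-1,3-diols with vinyl acetate, which acylates the arm trans to the alkylidene substituent, and the only new element is the α-branched, conjugated angeloyl donor, which should pass through the same serine-hydrolase mechanism more slowly, as crotonyl and methacryloyl donors do. No ring closes and no stereocentre forms; the one new stereo-element is the geometry of the C2=C3 alkene, and it is fixed purely by the site of acylation because C2 of 2 carries two identical arms. The step needs site selectivity between the arm cis to H and the arm cis to CH3 and a stop at the monoester: the enzyme pocket supplies the first, while 1.1 equiv of 3, the lower reactivity of monoester 4 and monitoring supply the second. The hindered anhydride should not acylate a primary alcohol at a useful rate without base or a nucleophilic catalyst, so no unselective background reaction is expected. The medium is neutral and dry, so neither Z-to-E isomerisation of the angeloyl group nor 1,3-acyl migration between the two arms of 4 should occur, and 4 is taken on promptly for the same reason.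

Step 3
Reactants: 4 (E)-2-(hydroxymethyl)but-2-enyl angelate
Product: 5 (Z)-2-formylbut-2-enyl angelate [CHO cis to the C3 methyl]
Conditions: TEMPO (10 mol%), PhI(OAc)2 (1.1 equiv), CH2Cl2, 0 °C → rt; aq Na2S2O3; crude used at once
Reagents that add atoms: none
Why: Oxoammonium oxidation (TEMPO with PhI(OAc)2) of a primary allylic alcohol stops at the aldehyde under nearly neutral, non-nucleophilic conditions in which Z-allylic alcohols are known to keep their geometry and the angelate ester is inert, and the Z-enal is not chromatographed.

Step 4
Reactants: 5 (Z)-2-formylbut-2-enyl angelate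
Product: 6 (Z)-2-(angeloyloxymethyl)but-2-enoic acid [CO2H cis to the C3 methyl]
Conditions: NaClO2, NaH2PO4, 2-methylbut-2-ene, t-BuOH/H2O, 0 °C → rt
Reagents that add atoms: sodium chlorite, [Na+].[O-]Cl=O
Why: The Pinnick oxidation converts α,β-unsaturated aldehydes into the acids at pH 3–4 without shifting or isomerising the double bond, while 2-methylbut-2-ene traps the HOCl that could otherwise attack the two alkenes.

Step 5
Reactants: 7 3,4,5-trimethoxybenzaldehyde
Product: 8 (S)-1-(3,4,5-trimethoxyphenyl)propan-1-ol
Conditions: Et2Zn (2 equiv), (−)-DAIB [(2S)-3-exo-(dimethylamino)isoborneol] (5 mol%), toluene, 0 °C; aq NH4Cl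
Reagents that add atoms: diethylzinc, CC[Zn]CC
Why: Amino-alcohol-catalysed enantioselective addition of diethylzinc to an aryl aldehyde, in which the chiral zinc aminoalkoxide formed from (−)-DAIB delivers the ethyl group to the Si face of the aldehyde, should give the (S)-carbinol as it does with benzaldehyde, and this sets the only stereocentre of the target.

Step 6
Reactants: 6 (Z)-2-(angeloyloxymethyl)but-2-enoic acid; 8 (S)-1-(3,4,5-trimethoxyphenyl)propan-1-ol
Product: 10 (1S)-1-(3,4,5-trimethoxyphenyl)propyl (2Z)-2-(angeloyloxymethyl)but-2-enoate (the target), via mixed 2,4,6-trichlorobenzoic anhydride 9 (not isolated)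
Conditions: 2,4,6-Cl3C6H2COCl (1.05 equiv), Et3N (1.1 equiv), toluene, rt; then 8 (1.3 equiv), 75 °C
Reagents that add atoms: 2,4,6-trichlorobenzoyl chloride, O=C(Cl)c1c(Cl)cc(Cl)cc1Cl (its atoms stay in 9 only; none are left in 10)
Why: This is a Yamaguchi-type mixed-anhydride esterification run thermally without DMAP, the protocol established for angelic acid: the alcohol attacks the less shielded enoyl carbonyl of 9 with no nucleophilic catalyst present, so the Z-enoate is neither isomerised by conjugate addition nor stripped of its allylic angelate by SN2′ attack, and since only the O–H bond of 8 reacts the (S)-centre is retained.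

**Compound list**

1 | diethyl ethylidenemalonate | CCOC(=O)C(=CC)C(=O)OCC | starting material
2 | 2-ethylidenepropane-1,3-diol | CC=C(CO)CO | intermediate
3 | angelic anhydride [(2Z)-2-methylbut-2-enoic anhydride] | C/C=C(/C)C(=O)OC(=O)/C(C)=C\C | starting material
4 | (E)-2-(hydroxymethyl)but-2-enyl angelate | C/C=C(/C)C(=O)OC/C(CO)=C/C | intermediate
5 | (Z)-2-formylbut-2-enyl angelate | C/C=C(/C)C(=O)OC/C(C=O)=C/C | intermediate
6 | (Z)-2-(angeloyloxymethyl)but-2-enoic acid | C/C=C(/C)C(=O)OC/C(=C/C)C(=O)O | intermediate
7 | 3,4,5-trimethoxybenzaldehyde | O=Cc1cc(OC)c(OC)c(OC)c1 | starting material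
8 | (S)-1-(3,4,5-trimethoxyphenyl)propan-1-ol | O[C@@H](CC)c1cc(OC)c(OC)c(OC)c1 | intermediate
9 | (Z)-2-(angeloyloxymethyl)but-2-enoic 2,4,6-trichlorobenzoic anhydride | C/C=C(/C)C(=O)OC/C(=C/C)C(=O)OC(=O)c1c(Cl)cc(Cl)cc1Cl | intermediate
10 | (1S)-1-(3,4,5-trimethoxyphenyl)propyl (2Z)-2-{[(2Z)-2-methylbut-2-enoyloxy]methyl}but-2-enoate | C/C=C(/C)C(=O)OC/C(=C/C)C(=O)O[C@@H](CC)c1cc(OC)c(OC)c(OC)c1 | target

**Step count**

Total: 6 steps. Longest linear sequence: 5 steps (1 → 2 → 4 → 5 → 6 → 10; steps 1, 2, 3, 4 and 6). The alcohol branch (step 5) is one step.

**Steps most likely to fail**

1. Step 2 (proposed new method). The angeloyl enzyme may form too slowly from a hindered, conjugated anhydride, so that conversion stalls. The larger acyl group may also erode the site selectivity between the two arms, or acylation may run on to the diester.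
Fallback, from diol 2, returning at 4, using known chemistry only. Diol 2 is monoacetylated with vinyl acetate and the same lipase, the documented reaction of this diol class, to give (E)-2-(hydroxymethyl)but-2-enyl acetate F1. The free arm is capped with 3,4-dihydro-2H-pyran and pyridinium p-toluenesulfonate in CH2Cl2 to give (E)-2-[(tetrahydro-2H-pyran-2-yloxy)methyl]but-2-enyl acetate F2; an acetal is chosen because it cannot migrate between the arms. K2CO3 in MeOH at 0 °C removes the acetate to give (Z)-2-[(tetrahydro-2H-pyran-2-yloxy)methyl]but-2-en-1-ol F3. Its lithium alkoxide (LiN(SiMe3)2, THF, −78 °C) is acylated with anhydride 3, a base-mediated angeloylation known to keep the Z geometry of the acyl group, to give (E)-2-[(tetrahydro-2H-pyran-2-yloxy)methyl]but-2-enyl angelate F4. Pyridinium p-toluenesulfonate in MeOH then frees the hydroxyl and delivers 4.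

2. Step 6. Acylation of the secondary benzylic alcohol may be sluggish at 75 °C, which would give time for thermal Z-to-E isomerisation of the activated enoyl unit. Ionisation at the electron-rich benzylic carbon in the warm, weakly acidic medium could erode the (S)-configuration.
Fallback, from aldehyde 7 and acid 6, returning at 10. Aldehyde 7 is ethylated with Et2Zn under the enantiomeric catalyst (+)-DAIB to give (R)-1-(3,4,5-trimethoxyphenyl)propan-1-ol F5. F5 is coupled with acid 6 under Mitsunobu conditions: the PPh3/DIAD betaine is preformed in toluene at 0 °C so that no free phosphine meets the enoate, then 6 and F5 are added at −20 °C. Here the alcohol is activated instead of the acid, so the carboxylate of 6 acts only as an O-nucleophile and its Z-enoate is untouched, and SN2 displacement with inversion should give the (S)-ester 10.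

3. Step 3. The Z-enal may isomerise to the more stable E-isomer through acid traces while it accumulates, is concentrated or is handled. A 1,3-acyl shift in 4 before oxidation would have the same effect on the geometry.
Fallback, from 4, returning at 6. The two-stage sequence through a handled aldehyde is replaced by a single-stage alcohol-to-acid oxidation: catalytic TEMPO, catalytic NaOCl and stoichiometric NaClO2 in MeCN/phosphate buffer (pH 6.7) at 35 °C. The aldehyde is then oxidised on as fast as it forms, so 5 never accumulates or meets silica gel; no new compound arises (entry F0).

**Further compounds**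

F1 | step 2 | (E)-2-(hydroxymethyl)but-2-enyl acetate | CC(=O)OC/C(CO)=C/C
F2 | step 2 | (E)-2-[(tetrahydro-2H-pyran-2-yloxy)methyl]but-2-enyl acetate (racemic at the acetal carbon) | CC(=O)OC/C(COC1CCCCO1)=C/C
F3 | step 2 | (Z)-2-[(tetrahydro-2H-pyran-2-yloxy)methyl]but-2-en-1-ol (racemic at the acetal carbon) | OC/C(COC1CCCCO1)=C/C
F4 | step 2 | (E)-2-[(tetrahydro-2H-pyran-2-yloxy)methyl]but-2-enyl angelate (racemic at the acetal carbon) | C/C=C(/C)C(=O)OC/C(COC1CCCCO1)=C/C
F5 | step 6 | (R)-1-(3,4,5-trimethoxyphenyl)propan-1-ol | O[C@H](CC)c1cc(OC)c(OC)c(OC)c1
F0 | step 3 | none | none
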